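The oxolane (O1, C2 bearing ring A, C3, C4, C5 bearing ring B) is disconnected at C2–C3. The feature exploited is the C2–H bond of a ring A benzyl ether: O1 and the para-oxygenated ring A make it hydridic, and it lies 1,5 to C3. A rhodium carbene generated at C3 from an α-diazo ester inserts into this bond. That forms C2–C3, closes the ring and sets C2 and C3 in one operation under the control of C4 and C5. The precursor is an acyclic, anti-configured 4-aryl-4-(arylmethoxy)-3-methyl-2-diazobutanoate from a catalytic asymmetric crotylboration. Its ester carbon later becomes the C3 methyl group.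

Key step: step 9

Assumption: the (R)-configured phosphoric acid is taken to direct crotyl transfer to the Re face of 2, as it does for other aryl aldehydes (the (S)-acid would be used if the antipode formed), and no separate equilibration of the C3 ester is scheduled because the chair model and the thermodynamic preference are expected to favour the same C3 epimer.

Step 1
Reactants: 1 3-hydroxy-4,5-dimethoxybenzaldehyde
Product: 2 3-(benzyloxy)-4,5-dimethoxybenzaldehyde
Conditions: BnBr, K2CO3, DMF, rt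
Reagents that add atoms: benzyl bromide, BrCc1ccccc1
Why: Williamson O-alkylation of the phenoxide, the only nucleophile present; the benzyl ether survives every base, hydride and oxidant used later and leaves in the final step.

Step 2
Reactants: 2 3-(benzyloxy)-4,5-dimethoxybenzaldehyde; 3 (E)-crotylboronic acid pinacol ester
Product: 5 (1R,2R)-1-[3-(benzyloxy)-4,5-dimethoxyphenyl]-2-methylbut-3-en-1-ol, via O-pinacolboryl ether 4 (not isolated)
Conditions: (R)-3,3'-bis(2,4,6-triisopropylphenyl)-1,1'-binaphthalene-2,2'-diyl hydrogen phosphate (5 mol %), toluene, −30 °C; aqueous work-up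
Reagents that add atoms: none
Why: Chiral-phosphoric-acid-catalysed crotylboration through a closed six-membered chair: the E-boronate transfers its geometry into the anti (future 4,5-trans) relationship, and the (R)-acid, hydrogen-bonded to a boronate oxygen and the formyl hydrogen, directs attack to the Re face of 2, which sets C5 as R and C4 as R.

Step 3
Reactants: 6 4-(benzyloxy)-3-methoxybenzyl alcohol
Product: 7 4-(benzyloxy)-3-methoxybenzyl chloride
Conditions: SOCl2, CH2Cl2, 0 °C
Reagents that add atoms: thionyl chloride, O=S(Cl)Cl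
Why: Chlorodehydroxylation through the chlorosulfite, fast for this electron-rich benzylic alcohol; the crystalline chloride is preferred to the bromide because it can be stored without self-alkylation.

Step 4
Reactants: 5 (1R,2R)-1-[3-(benzyloxy)-4,5-dimethoxyphenyl]-2-methylbut-3-en-1-ol; 7 4-(benzyloxy)-3-methoxybenzyl chloride
Product: 8 (1R,2R)-1-[3-(benzyloxy)-4,5-dimethoxyphenyl]-2-methylbut-3-en-1-yl 4-(benzyloxy)-3-methoxybenzyl ether
Conditions: NaH, DMF, 0 °C to rt
Reagents that add atoms: none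
Why: Williamson ether synthesis in which the sodium alkoxide of 5 displaces chloride from the highly SN2-active benzylic halide 7; the C5–O bond is never broken, so C4 and C5 are untouched.

Step 5
Reactants: 8 (1R,2R)-1-[3-(benzyloxy)-4,5-dimethoxyphenyl]-2-methylbut-3-en-1-yl 4-(benzyloxy)-3-methoxybenzyl ether
Product: 10 (3R,4R)-4-{[4-(benzyloxy)-3-methoxybenzyl]oxy}-4-[3-(benzyloxy)-4,5-dimethoxyphenyl]-3-methylbutan-1-ol, via B-alkyl-9-BBN adduct 9 (not isolated)
Conditions: 9-BBN, THF, 0 °C to rt; then NaOH, H2O2, 0 °C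
Reagents that add atoms: 9-borabicyclo[3.3.1]nonane, [H]B1C2CCCC1CCC2 (boron stays only in 9); hydrogen peroxide, OO
Why: Brown hydroboration–oxidation: the bulky borane places boron on the terminal alkene carbon and alkaline peroxide replaces it by OH, while all ethers are inert and no stereocentre is formed or touched.

Step 6
Reactants: 10 (3R,4R)-4-{[4-(benzyloxy)-3-methoxybenzyl]oxy}-4-[3-(benzyloxy)-4,5-dimethoxyphenyl]-3-methylbutan-1-ol
Product: 12 (3R,4R)-4-{[4-(benzyloxy)-3-methoxybenzyl]oxy}-4-[3-(benzyloxy)-4,5-dimethoxyphenyl]-3-methylbutanoic acid, via aldehyde 11 (not isolated)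
Conditions: 2,2,6,6-tetramethylpiperidine-1-oxyl (TEMPO, cat.), PhI(OAc)2, MeCN–H2O, rt
Reagents that add atoms: water, O
Why: Oxoammonium-mediated (TEMPO) oxidation with PhI(OAc)2 as terminal oxidant takes the alcohol to the aldehyde and, through its hydrate, to the acid; the chlorine-free system spares the electron-rich rings, and C4 is safe because the enolisable position is the C3 methylene.

Step 7
Reactants: 12 (3R,4R)-4-{[4-(benzyloxy)-3-methoxybenzyl]oxy}-4-[3-(benzyloxy)-4,5-dimethoxyphenyl]-3-methylbutanoic acid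
Product: 13 methyl (3R,4R)-4-{[4-(benzyloxy)-3-methoxybenzyl]oxy}-4-[3-(benzyloxy)-4,5-dimethoxyphenyl]-3-methylbutanoate
Conditions: MeI, K2CO3, DMF, rt
Reagents that add atoms: iodomethane, CI
Why: SN2 O-alkylation of the carboxylate, a mild esterification that avoids the acid to which the doubly benzylic ether is sensitive.

Step 8
Reactants: 13 methyl (3R,4R)-4-{[4-(benzyloxy)-3-methoxybenzyl]oxy}-4-[3-(benzyloxy)-4,5-dimethoxyphenyl]-3-methylbutanoate
Product: 15 methyl (3R,4R)-4-{[4-(benzyloxy)-3-methoxybenzyl]oxy}-4-[3-(benzyloxy)-4,5-dimethoxyphenyl]-2-diazo-3-methylbutanoate, via α-trifluoroacetyl ester 14 (not isolated)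
Conditions: LiN(SiMe3)2, THF, −78 °C; CF3CO2CH2CF3, −78 °C; aq NH4Cl; then 4-AcNHC6H4SO2N3, Et3N, MeCN, rt
Reagents that add atoms: 2,2,2-trifluoroethyl trifluoroacetate, O=C(OCC(F)(F)F)C(F)(F)F (acyl group stays only in 14); 4-acetamidobenzenesulfonyl azide, CC(=O)Nc1ccc(cc1)S(=O)(=O)N=[N+]=[N-]
Why: Detrifluoroacetylative variant of the Regitz diazo transfer: a plain ester is too weakly acidic for direct transfer, so its lithium enolate is first C-acylated (crossed Claisen condensation) to 14, whose stabilised enolate adds to the sulfonyl azide and then expels the N-sulfonyl trifluoroacetamide; the enolate has no β-leaving group and C4 and C5 stay intact.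

Step 9
Reactants: 15 methyl (3R,4R)-4-{[4-(benzyloxy)-3-methoxybenzyl]oxy}-4-[3-(benzyloxy)-4,5-dimethoxyphenyl]-2-diazo-3-methylbutanoate
Product: 16 methyl (2S,3S,4R,5R)-2-[4-(benzyloxy)-3-methoxyphenyl]-5-[3-(benzyloxy)-4,5-dimethoxyphenyl]-4-methyloxolane-3-carboxylate
Conditions: slow addition of 15 to Rh2(O2CCPh3)4 (1 mol %), CH2Cl2 (0.01 M), −78 °C, then slow warming to 0 °C
Reagents that add atoms: none
Why: Loss of N2 from 15 at an axial site of Rh2(O2CCPh3)4 gives an electrophilic carbene at C3, whose vacant orbital takes up the C2–H bond in a concerted, asynchronous three-centre insertion (hydride-like transfer to C3, then C2–C3 bonding with release of the catalyst and retention at C2). The closest known reaction type is the dirhodium-tetracarboxylate-catalysed 1,5 C–H insertion of α-alkyl-α-diazo esters next to an ether oxygen, which gives oxolane-3-carboxylates. The single ring closes by C2–C3 bond formation through a chair-like six-centre array (C3, C4, C5, O1, C2 and the migrating hydrogen), that is, a 1,5 insertion giving the five-membered ring. C2 is set by the existing C4 and C5 centres: with ring B, the C4 methyl and ring A all pseudo-equatorial, only the pro-S hydrogen of the OCH2 group reaches the carbene, which gives the 2,5-cis ring (C2 S). C3 is set in the same array, because the migrating hydrogen sits on the face that carries both aryl groups and stays there on C3, so the ester ends up trans to ring A and cis to the C4 methyl (C3 S); this is also expected to be the more stable epimer, so any leakage can be corrected by brief NaOMe/MeOH treatment. Insertion must outrun the 1,2-hydride shift from C4–H, attack on the ortho carbons of ring B and carbene dimerisation, and this is secured by the double activation of C2–H (O1 plus the para-benzyloxy donor of ring A), by the inductive deactivation of C4–H by the C5 oxygen and its gauche, non-aligned position in the chair, by ring B lying anti to C3 in that chair, and by the bulky carboxylate walls, low temperature and high dilution.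

Step 10
Reactants: 16 methyl (2S,3S,4R,5R)-2-[4-(benzyloxy)-3-methoxyphenyl]-5-[3-(benzyloxy)-4,5-dimethoxyphenyl]-4-methyloxolane-3-carboxylate
Product: 17 {(2S,3R,4R,5R)-2-[4-(benzyloxy)-3-methoxyphenyl]-5-[3-(benzyloxy)-4,5-dimethoxyphenyl]-4-methyloxolan-3-yl}methanol
Conditions: LiAlH4, THF, 0 °C
Reagents that add atoms: none
Why: Ester reduction with LiAlH4, where hydride addition is much faster than enolisation at 0 °C, so C3 keeps its spatial arrangement (the descriptor changes only through priorities) and the ethers are inert.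

Step 11
Reactants: 17 {(2S,3R,4R,5R)-2-[4-(benzyloxy)-3-methoxyphenyl]-5-[3-(benzyloxy)-4,5-dimethoxyphenyl]-4-methyloxolan-3-yl}methanol
Product: 18 {(2S,3R,4R,5R)-2-[4-(benzyloxy)-3-methoxyphenyl]-5-[3-(benzyloxy)-4,5-dimethoxyphenyl]-4-methyloxolan-3-yl}methyl methanesulfonate
Conditions: MsCl, Et3N, CH2Cl2, 0 °C
Reagents that add atoms: methanesulfonyl chloride, CS(=O)(=O)Cl
Why: Sulfonylation of the only free hydroxyl group, which turns it into a leaving group without touching a stereocentre.

Step 12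
Reactants: 18 {(2S,3R,4R,5R)-2-[4-(benzyloxy)-3-methoxyphenyl]-5-[3-(benzyloxy)-4,5-dimethoxyphenyl]-4-methyloxolan-3-yl}methyl methanesulfonate
Product: 19 (2S,3S,4R,5R)-2-[4-(benzyloxy)-3-methoxyphenyl]-5-[3-(benzyloxy)-4,5-dimethoxyphenyl]-3,4-dimethyloxolane
Conditions: LiEt3BH, THF, 0 °C to rt
Reagents that add atoms: none
Why: SN2 hydride displacement of a primary sulfonate; LiEt3BH is the most nucleophilic common hydride and copes with the β-branched carbon, and the reacting CH2 is not stereogenic.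

Step 13
Reactants: 19 (2S,3S,4R,5R)-2-[4-(benzyloxy)-3-methoxyphenyl]-5-[3-(benzyloxy)-4,5-dimethoxyphenyl]-3,4-dimethyloxolane
Product: 20 4-[(2S,3S,4R,5R)-5-(3-hydroxy-4,5-dimethoxyphenyl)-3,4-dimethyloxolan-2-yl]-2-methoxyphenol
Conditions: H2 (1 atm), 10% Pd/C, EtOAc, rt
Reagents that add atoms: none
Why: Catalytic hydrogenolysis: the two aryl benzyl ethers are cleaved far faster than the hindered benzylic C2–O1 and C5–O1 bonds of the ring under neutral conditions at one atmosphere, so stopping after two equivalents of H2 should release both phenols with all four stereocentres intact.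

Compound list

1 | 3-hydroxy-4,5-dimethoxybenzaldehyde | COc1cc(C=O)cc(O)c1OC | starting material
2 | 3-(benzyloxy)-4,5-dimethoxybenzaldehyde | COc1cc(C=O)cc(OCc2ccccc2)c1OC | intermediate
3 | (E)-crotylboronic acid pinacol ester | C/C=C/CB1OC(C)(C)C(C)(C)O1 | starting material
4 | 2-{[(1R,2R)-1-(3-benzyloxy-4,5-dimethoxyphenyl)-2-methylbut-3-en-1-yl]oxy}-4,4,5,5-tetramethyl-1,3,2-dioxaborolane | CC1(C)OB(O[C@@H](c2cc(OCc3ccccc3)c(OC)c(OC)c2)[C@H](C)C=C)OC1(C)C | intermediate
5 | (1R,2R)-1-[3-(benzyloxy)-4,5-dimethoxyphenyl]-2-methylbut-3-en-1-ol (anti) | O[C@@H](c1cc(OCc2ccccc2)c(OC)c(OC)c1)[C@H](C)C=C | intermediate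
6 | 4-(benzyloxy)-3-methoxybenzyl alcohol (O-benzylvanillyl alcohol) | COc1cc(CO)ccc1OCc1ccccc1 | starting material
7 | 4-(benzyloxy)-3-methoxybenzyl chloride | COc1cc(CCl)ccc1OCc1ccccc1 | intermediate
8 | (1R,2R)-1-[3-(benzyloxy)-4,5-dimethoxyphenyl]-2-methylbut-3-en-1-yl 4-(benzyloxy)-3-methoxybenzyl ether | COc1cc(CO[C@@H](c2cc(OCc3ccccc3)c(OC)c(OC)c2)[C@H](C)C=C)ccc1OCc1ccccc1 | intermediate
9 | 9-[(3R,4R)-4-{[4-(benzyloxy)-3-methoxybenzyl]oxy}-4-(3-benzyloxy-4,5-dimethoxyphenyl)-3-methylbutyl]-9-borabicyclo[3.3.1]nonane | COc1cc(CO[C@@H](c2cc(OCc3ccccc3)c(OC)c(OC)c2)[C@H](C)CCB2C3CCCC2CCC3)ccc1OCc1ccccc1 | intermediate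
10 | (3R,4R)-4-{[4-(benzyloxy)-3-methoxybenzyl]oxy}-4-[3-(benzyloxy)-4,5-dimethoxyphenyl]-3-methylbutan-1-ol | COc1cc(CO[C@@H](c2cc(OCc3ccccc3)c(OC)c(OC)c2)[C@H](C)CCO)ccc1OCc1ccccc1 | intermediate
11 | (3R,4R)-4-{[4-(benzyloxy)-3-methoxybenzyl]oxy}-4-[3-(benzyloxy)-4,5-dimethoxyphenyl]-3-methylbutanal | COc1cc(CO[C@@H](c2cc(OCc3ccccc3)c(OC)c(OC)c2)[C@H](C)CC=O)ccc1OCc1ccccc1 | intermediate
12 | (3R,4R)-4-{[4-(benzyloxy)-3-methoxybenzyl]oxy}-4-[3-(benzyloxy)-4,5-dimethoxyphenyl]-3-methylbutanoic acid | COc1cc(CO[C@@H](c2cc(OCc3ccccc3)c(OC)c(OC)c2)[C@H](C)CC(=O)O)ccc1OCc1ccccc1 | intermediate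
13 | methyl (3R,4R)-4-{[4-(benzyloxy)-3-methoxybenzyl]oxy}-4-[3-(benzyloxy)-4,5-dimethoxyphenyl]-3-methylbutanoate | COc1cc(CO[C@@H](c2cc(OCc3ccccc3)c(OC)c(OC)c2)[C@H](C)CC(=O)OC)ccc1OCc1ccccc1 | intermediate
14 | methyl (3R,4R)-4-{[4-(benzyloxy)-3-methoxybenzyl]oxy}-4-[3-(benzyloxy)-4,5-dimethoxyphenyl]-3-methyl-2-(trifluoroacetyl)butanoate (C2 epimers) | COc1cc(CO[C@@H](c2cc(OCc3ccccc3)c(OC)c(OC)c2)[C@H](C)C(C(=O)C(F)(F)F)C(=O)OC)ccc1OCc1ccccc1 | intermediate
15 | methyl (3R,4R)-4-{[4-(benzyloxy)-3-methoxybenzyl]oxy}-4-[3-(benzyloxy)-4,5-dimethoxyphenyl]-2-diazo-3-methylbutanoate (3,4-anti) | COc1cc(CO[C@@H](c2cc(OCc3ccccc3)c(OC)c(OC)c2)[C@H](C)C(=[N+]=[N-])C(=O)OC)ccc1OCc1ccccc1 | intermediate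
16 | methyl (2S,3S,4R,5R)-2-[4-(benzyloxy)-3-methoxyphenyl]-5-[3-(benzyloxy)-4,5-dimethoxyphenyl]-4-methyloxolane-3-carboxylate (2,3-trans, 3,4-cis, 4,5-trans) | COc1cc([C@H]2O[C@@H](c3cc(OCc4ccccc4)c(OC)c(OC)c3)[C@H](C)[C@@H]2C(=O)OC)ccc1OCc1ccccc1 | intermediate
17 | {(2S,3R,4R,5R)-2-[4-(benzyloxy)-3-methoxyphenyl]-5-[3-(benzyloxy)-4,5-dimethoxyphenyl]-4-methyloxolan-3-yl}methanol | COc1cc([C@H]2O[C@@H](c3cc(OCc4ccccc4)c(OC)c(OC)c3)[C@H](C)[C@@H]2CO)ccc1OCc1ccccc1 | intermediate
18 | {(2S,3R,4R,5R)-2-[4-(benzyloxy)-3-methoxyphenyl]-5-[3-(benzyloxy)-4,5-dimethoxyphenyl]-4-methyloxolan-3-yl}methyl methanesulfonate | COc1cc([C@H]2O[C@@H](c3cc(OCc4ccccc4)c(OC)c(OC)c3)[C@H](C)[C@@H]2COS(C)(=O)=O)ccc1OCc1ccccc1 | intermediate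
19 | (2S,3S,4R,5R)-2-[4-(benzyloxy)-3-methoxyphenyl]-5-[3-(benzyloxy)-4,5-dimethoxyphenyl]-3,4-dimethyloxolane | COc1cc([C@H]2O[C@@H](c3cc(OCc4ccccc4)c(OC)c(OC)c3)[C@H](C)[C@@H]2C)ccc1OCc1ccccc1 | intermediate
20 | 4-[(2S,3S,4R,5R)-5-(3-hydroxy-4,5-dimethoxyphenyl)-3,4-dimethyloxolan-2-yl]-2-methoxyphenol | COc1cc([C@H]2O[C@@H](c3cc(O)c(OC)c(OC)c3)[C@H](C)[C@@H]2C)ccc1O | target

Total step count: 13. Longest linear sequence: 12 steps (steps 1, 2 and 4 to 13; step 3 is a one-step side branch).

Steps most likely to fail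

Step 9. The carbene may be consumed by 1,2-hydride migration from C4–H or by electrophilic attack on ring B. The closure may also discriminate poorly between the two C2 hydrogens. A change of carboxylate (Rh2(O2CCMe3)4) would be tried first.

The real fallback gives up the insertion. It sets out from 5 and comes back at 19.
- Hydroboration–oxidation (9-BBN; NaOH, H2O2) should give (1R,2R)-1-aryl-2-methylbutane-1,4-diol F1.
- TEMPO/PhI(OAc)2 should lactonise it to the 4,5-trans lactone F2.
- Methylation (LiN(iPr)2, MeI, −78 °C) enters anti to the C4 methyl and gives the 3,4-trans dimethyl lactone F3.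
- Re-enolisation and kinetic protonation with 2,6-di-tert-butyl-4-methylphenol, again anti to the C4 methyl, inverts C3 to the 3,4-cis dimethyl lactone F4.
- Addition of (4-benzyloxy-3-methoxyphenyl)lithium F5, made from 1-(benzyloxy)-4-bromo-2-methoxybenzene and n-BuLi, gives the hemiketal F6.
- Immediate reduction with LiAlH4 gives the 1,4-diol F7 as a mixture at C2.
- Catalytic camphorsulfonic acid in CH2Cl2 ionises the ring A benzylic alcohol, and the C5 hydroxyl closes the ring.

With C3 and C4 fixed and cis, both aryl groups prefer to sit trans to their neighbouring methyl groups. This reversible SN1 cycloetherification should therefore funnel into 19, and steps 10 to 12 are skipped.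

Step 8. C-acylation of the hindered, β-branched enolate may be incomplete, or the activated ester may undergo retro-Claisen cleavage without nitrogen transfer.

The fallback sets out from 13 and comes back at 15. It replaces deacylative diazo transfer by azide transfer followed by azide-to-diazo conversion.
- KN(SiMe3)2, then 2,4,6-triisopropylbenzenesulfonyl azide with an acetic acid quench, gives the α-azido ester F8.
- N-succinimidyl 3-(diphenylphosphino)propanoate in aqueous THF traps the Staudinger-type phosphazide by intramolecular acylation to give the acyl triazene F9.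
- F9 fragments to 15 on treatment with NaHCO3 or DBU.

Step 13. Over-reduction may open the ring by hydrogenolysis of C2–O1 or C5–O1, and acidic catalyst batches may cause benzylic epimerisation.

The fallback sets out from 19 and comes back at 20. It is non-reductive: BCl3 with pentamethylbenzene as a non-basic benzyl-cation scavenger, CH2Cl2, −78 °C. No ring C–O bond can be hydrogenolysed this way. Reversible ionisation at C2 or C5 would be harmless, because the target already has the favoured aryl-trans-to-methyl arrangement at both centres. This fallback makes no further compound F0.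

Further compounds

F1 | step 9 | (1R,2R)-1-[3-(benzyloxy)-4,5-dimethoxyphenyl]-2-methylbutane-1,4-diol | O[C@@H](c1cc(OCc2ccccc2)c(OC)c(OC)c1)[C@H](C)CCO
F2 | step 9 | (4R,5R)-5-[3-(benzyloxy)-4,5-dimethoxyphenyl]-4-methyloxolan-2-one | O1[C@@H](c2cc(OCc3ccccc3)c(OC)c(OC)c2)[C@H](C)CC1=O
F3 | step 9 | (3R,4R,5R)-5-[3-(benzyloxy)-4,5-dimethoxyphenyl]-3,4-dimethyloxolan-2-one (3,4-trans) | O1[C@@H](c2cc(OCc3ccccc3)c(OC)c(OC)c2)[C@H](C)[C@@H](C)C1=O
F4 | step 9 | (3S,4R,5R)-5-[3-(benzyloxy)-4,5-dimethoxyphenyl]-3,4-dimethyloxolan-2-one (3,4-cis) | O1[C@@H](c2cc(OCc3ccccc3)c(OC)c(OC)c2)[C@H](C)[C@H](C)C1=O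
F5 | step 9 | (4-benzyloxy-3-methoxyphenyl)lithium | [Li]c1ccc(OCc2ccccc2)c(OC)c1
F6 | step 9 | (3S,4R,5R)-2-[4-(benzyloxy)-3-methoxyphenyl]-5-[3-(benzyloxy)-4,5-dimethoxyphenyl]-3,4-dimethyloxolan-2-ol (C2 anomers) | COc1cc(C2(O)O[C@@H](c3cc(OCc4ccccc4)c(OC)c(OC)c3)[C@H](C)[C@@H]2C)ccc1OCc1ccccc1
F7 | step 9 | (2S,3R,4R)-1-[4-(benzyloxy)-3-methoxyphenyl]-4-[3-(benzyloxy)-4,5-dimethoxyphenyl]-2,3-dimethylbutane-1,4-diol (C1 epimers) | O[C@@H](c1cc(OCc2ccccc2)c(OC)c(OC)c1)[C@H](C)[C@H](C)C(O)c1ccc(OCc2ccccc2)c(OC)c1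
F8 | step 8 | methyl (3R,4R)-2-azido-4-{[4-(benzyloxy)-3-methoxybenzyl]oxy}-4-[3-(benzyloxy)-4,5-dimethoxyphenyl]-3-methylbutanoate (C2 epimers) | COc1cc(CO[C@@H](c2cc(OCc3ccccc3)c(OC)c(OC)c2)[C@H](C)C(N=[N+]=[N-])C(=O)OC)ccc1OCc1ccccc1
F9 | step 8 | 3-acyl triazene of F8 with 3-(diphenylphosphoryl)propanoyl on the terminal nitrogen | COc1cc(CO[C@@H](c2cc(OCc3ccccc3)c(OC)c(OC)c2)[C@H](C)C(N=NNC(=O)CCP(=O)(c2ccccc2)c2ccccc2)C(=O)OC)ccc1OCc1ccccc1
F0 | step 13 | none | none
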